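**Retrosynthetic overview**
1. The last bonds made are the C19–O acyl bond (silyl-protected p-coumaric acid onto the 8α,19-diol) and C12–C13 (a 12-iodide with the 2-butadienyl Grignard reagent from chloroprene).
2. Ring B, with C10, C9 and C8, comes from cationic closure C9–C10 of a monocyclic (E)-β,γ-unsaturated acid with capture of C8 by the carboxyl (8α,12-lactone), relayed from C5.
3. Ring A comes first, by a catalytic enantioselective Diels–Alder reaction of methacrolein (C3, C4, C18, C19) with the terminal diene of a triene ester (bonds C2–C3 and C4–C5). The strategy rests on the quaternary C4 of ring A (C18 methyl, oxidised C19) lying next to C5, whose C6 branch is cis to C19, i.e. the formyl-endo adduct.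
4. The triene ester comes from geraniol by C1 carbonylation, SeO2 oxidation of the terminal E-methyl and methylenation.
5. Ring order: A (step 5), then B together with the lactone (step 9).

Key step: step 5

Remark: labdane numbering (C1–C20) is used for the atoms of all intermediates. The choice of the (S)-catalyst in step 5 rests on the formyl C–H···O binding model for 2-substituted acroleins and is an expectation, not an established result for this diene.

**Route**

Step 1
Reactants: 1 geraniol
Product: 2 geranyl methyl carbonate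
Conditions: ClCO2Me, pyridine, CH2Cl2, 0 °C
Reagents that add atoms: methyl chloroformate, COC(=O)Cl
Why: O-acylation of the primary allylic alcohol with a chloroformate under pyridine gives the mixed carbonate without touching the alkenes.

Step 2
Reactants: 2 geranyl methyl carbonate
Product: 3 methyl (3E)-4,8-dimethylnona-3,7-dienoate
Conditions: Pd(OAc)2 (2 mol%), PPh3 (4 mol%), CO (30 bar), THF, 50 °C
Reagents that add atoms: carbon monoxide, [C-]#[O+]
Why: Tsuji decarboxylative carbonylation: oxidative addition gives the π-allylpalladium methoxide with loss of CO2, CO inserts at the unsubstituted allyl terminus and methoxide releases the β,γ-unsaturated methyl ester, the syn π-allyl geometry preserving the E alkene (any 3Z isomer is to be removed on AgNO3–silica).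

Step 3
Reactants: 3 methyl (3E)-4,8-dimethylnona-3,7-dienoate
Product: 5 methyl (3E,7E)-4,8-dimethyl-9-oxonona-3,7-dienoate, via methyl (3E,7E)-9-hydroxy-4,8-dimethylnona-3,7-dienoate 4 (not isolated)
Conditions: SeO2 (0.3 equiv), t-BuOOH (70% aq.), salicylic acid (cat.), CH2Cl2, 0 °C to rt; crude, then MnO2, CH2Cl2, rt
Reagents that add atoms: selenium dioxide (catalytic oxygen carrier), O=[Se]=O; tert-butyl hydroperoxide (terminal oxygen source), CC(C)(C)OO
Why: Sharpless catalytic SeO2 allylic oxidation (ene reaction, then [2,3]-shift) attacks the E-methyl of the terminal, most electron-rich isopropylidene group, the C3=C4 alkene being deactivated by the neighbouring ester, and MnO2 then converges the allylic alcohol/enal mixture on the (E)-enal.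

Step 4
Reactants: 5 methyl (3E,7E)-4,8-dimethyl-9-oxonona-3,7-dienoate
Product: 6 methyl (3E,7E)-4,8-dimethyldeca-3,7,9-trienoate
Conditions: Ph3PCH3Br (1.2 equiv), KHMDS (1.1 equiv), THF, 0 °C; then 5, −78 to 0 °C
Reagents that add atoms: methyltriphenylphosphonium bromide, C[P+](c1ccccc1)(c1ccccc1)c1ccccc1.[Br-]
Why: Wittig methylenation of the unhindered enal is much faster at −78 °C than attack on the ester or removal of its α-protons when no excess base is present, and leaves the E trisubstituted alkenes unchanged.

Step 5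
Reactants: 6 methyl (3E,7E)-4,8-dimethyldeca-3,7,9-trienoate; 7 methacrolein
Product: 8 methyl (3E)-6-[(1R,6S)-6-formyl-2,6-dimethylcyclohex-2-en-1-yl]-4-methylhex-3-enoate
Conditions: (S)-B-(o-tolyl)-diphenylprolinol oxazaborolidine (20 mol%), Tf2NH (17 mol%), 7 (2 equiv), CH2Cl2, −78 to −40 °C
Reagents that add atoms: none
Why: The boron-bound s-trans enal and the s-cis terminal diene of 6 combine in a concerted, asynchronous [4+2] in which the unsubstituted terminus C2 bonds first to the β-carbon C3 and C5 then bonds to C4, the reaction type being the cationic oxazaborolidine-catalysed Diels–Alder reaction of 2-methylacrolein with acyclic dienes. Ring A is closed by this intermolecular cycloaddition, which forms C2–C3 and C4–C5 and leaves the C1=C10 alkene. C4 is set by the catalyst, whose formyl C–H···O binding mode shields one enal face so that the diene adds to the Re face of C4 (expected for the (S)-catalyst; the (R)-catalyst is equally available should the sense prove opposite), and C5 follows from the formyl-endo approach of the E-configured diene, which places C19 cis to the C6 branch. The step needs ortho regiochemistry, endo orientation, one enal face and reaction at the conjugated diene only: the 1-alkyl terminus and the open CH2 end direct C4 to C5 as with 1-vinylcyclohexene-type dienes, Lewis-acid coordination favours formyl-endo, the catalyst supplies the face, and the isolated trisubstituted alkene and the ester are not dienes and bind the catalyst far less well than the aldehyde.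

Step 6
Reactants: 8 methyl (3E)-6-[(1R,6S)-6-formyl-2,6-dimethylcyclohex-2-en-1-yl]-4-methylhex-3-enoate
Product: 9 methyl (3E)-6-[(1R,6S)-6-(hydroxymethyl)-2,6-dimethylcyclohex-2-en-1-yl]-4-methylhex-3-enoate
Conditions: NaBH4, MeOH, 0 °C
Reagents that add atoms: none
Why: Borohydride reduction takes the neopentyl aldehyde to the C19 alcohol chemoselectively over the methyl ester and creates no stereocentre.

Step 7
Reactants: 9 methyl (3E)-6-[(1R,6S)-6-(hydroxymethyl)-2,6-dimethylcyclohex-2-en-1-yl]-4-methylhex-3-enoate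
Product: 10 methyl (3E)-6-[(1R,6S)-6-[(tert-butyldiphenylsilyloxy)methyl]-2,6-dimethylcyclohex-2-en-1-yl]-4-methylhex-3-enoate
Conditions: TBDPSCl, imidazole, DMAP (cat.), DMF, 40 °C
Reagents that add atoms: tert-butyl(chloro)diphenylsilane, CC(C)(C)[Si](Cl)(c1ccccc1)c1ccccc1
Why: Silylation of the primary (neopentyl) alcohol gives the most acid-stable common silyl ether, which keeps the C19 oxygen from capturing the C10 cation in step 9 and survives hydride and Grignard reagents later.

Step 8
Reactants: 10 methyl (3E)-6-[(1R,6S)-6-[(tert-butyldiphenylsilyloxy)methyl]-2,6-dimethylcyclohex-2-en-1-yl]-4-methylhex-3-enoate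
Product: 11 (3E)-6-[(1R,6S)-6-[(tert-butyldiphenylsilyloxy)methyl]-2,6-dimethylcyclohex-2-en-1-yl]-4-methylhex-3-enoic acid
Conditions: LiOH·H2O, THF/MeOH/H2O, rt; then dilute HCl to pH 3–4, 0 °C
Reagents that add atoms: lithium hydroxide (hydroxide oxygen), [Li+].[OH-]
Why: Saponification of the unhindered methyl ester at room temperature frees the carboxyl needed as internal nucleophile, the hindered TBDPS ether and the β,γ-alkene position being stable to these mild conditions.

Step 9
Reactants: 11 (3E)-6-[(1R,6S)-6-[(tert-butyldiphenylsilyloxy)methyl]-2,6-dimethylcyclohex-2-en-1-yl]-4-methylhex-3-enoic acid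
Product: 12 19-(tert-butyldiphenylsilyloxy)-13,14,15,16-tetranorlabdan-12,8α-olide (19-silyloxysclareolide; 4S,5R,8R,9R,10S)
Conditions: SnCl4 (2 equiv), CH2Cl2, −78 to −40 °C
Reagents that add atoms: none
Why: Cation–olefin cyclisation with lactone termination, of the type that converts monocyclohomofarnesic acid into sclareolide: protonation of the ring alkene at C1 gives the tertiary C10 cation, which the (E)-C8=C9 alkene attacks at C9 through a chair transition state with the C5 branch equatorial, so that C20 ends trans to H5 (C10 set from C5), and anti addition across the E-alkene with capture of C8 by the carboxyl gives C11 equatorial on C9 and the 8α (equatorial) C–O bond with C17 axial, while the bulky neopentyl silyl ether is a poor nucleophile and should survive SnCl4 at low temperature.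

Step 10
Reactants: 12 19-(tert-butyldiphenylsilyloxy)-13,14,15,16-tetranorlabdan-12,8α-olide
Product: 13 19-(tert-butyldiphenylsilyloxy)-13,14,15,16-tetranorlabdane-8α,12-diol
Conditions: LiAlH4, THF, 0 °C
Reagents that add atoms: none
Why: Hydride reduction opens the γ-lactone to the primary C12 alcohol and the tertiary 8α-alcohol without touching any stereocentre or the silyl ether.

Step 11
Reactants: 13 19-(tert-butyldiphenylsilyloxy)-13,14,15,16-tetranorlabdane-8α,12-diol
Product: 14 19-(tert-butyldiphenylsilyloxy)-8α,12-bis(triethylsilyloxy)-13,14,15,16-tetranorlabdane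
Conditions: TESOTf (3 equiv), 2,6-lutidine, CH2Cl2, −78 to 0 °C
Reagents that add atoms: triethylsilyl trifluoromethanesulfonate, CC[Si](CC)(CC)OS(=O)(=O)C(F)(F)F
Why: The silyl triflate silylates both the primary and the hindered tertiary hydroxyl, so that the C8 oxygen is masked before C12 is activated and cannot close the 8,12-ether.

Step 12
Reactants: 14 19-(tert-butyldiphenylsilyloxy)-8α,12-bis(triethylsilyloxy)-13,14,15,16-tetranorlabdane
Product: 15 19-(tert-butyldiphenylsilyloxy)-8α-(triethylsilyloxy)-13,14,15,16-tetranorlabdan-12-ol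
Conditions: PPTS (0.2 equiv), MeOH/CH2Cl2 (1:3), 0 °C
Reagents that add atoms: none
Why: Mild acid-catalysed methanolysis cleaves the unhindered primary triethylsilyl ether much faster than the tertiary one or the TBDPS ether.

Step 13
Reactants: 15 19-(tert-butyldiphenylsilyloxy)-8α-(triethylsilyloxy)-13,14,15,16-tetranorlabdan-12-ol
Product: 16 19-(tert-butyldiphenylsilyloxy)-12-iodo-8α-(triethylsilyloxy)-13,14,15,16-tetranorlabdane
Conditions: I2, PPh3, imidazole, CH2Cl2, 0 °C to rt
Reagents that add atoms: iodine, II
Why: Appel-type (Garegg–Samuelsson) iodination displaces the activated primary C12 oxygen by iodide in an SN2 step under buffered conditions that the silyl ethers tolerate.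

Step 14
Reactants: 17 chloroprene
Product: 18 buta-1,3-dien-2-ylmagnesium chloride (THF solution, titrated and used directly)
Conditions: Mg turnings, ZnCl2 (cat.), BrCH2CH2Br (activator), THF, reflux
Reagents that add atoms: magnesium, [Mg]
Why: Zinc-chloride-promoted insertion of activated magnesium into the vinylic C–Cl bond is the established preparation of this dienyl Grignard reagent.

Step 15
Reactants: 16 19-(tert-butyldiphenylsilyloxy)-12-iodo-8α-(triethylsilyloxy)-13,14,15,16-tetranorlabdane; 18 buta-1,3-dien-2-ylmagnesium chloride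
Product: 19 19-(tert-butyldiphenylsilyloxy)-8α-(triethylsilyloxy)labda-13(16),14-diene
Conditions: 18 (3 equiv), Li2CuCl4 (5 mol%), THF, −20 to 0 °C
Reagents that add atoms: none
Why: Kochi-type copper-catalysed sp3–sp2 coupling of a primary alkyl iodide with the dienyl Grignard reagent joins C12 to the metal-bearing carbon C13 and gives the 2-substituted 1,3-diene, the silyl ethers being inert to the reagent.

Step 16
Reactants: 19 19-(tert-butyldiphenylsilyloxy)-8α-(triethylsilyloxy)labda-13(16),14-diene
Product: 20 labda-13(16),14-diene-8α,19-diol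
Conditions: TBAF (5 equiv), THF, 50 °C
Reagents that add atoms: none
Why: Fluoride cleaves both silicon–oxygen bonds under non-acidic conditions that spare the acid-sensitive diene and the tertiary alcohol.

Step 17
Reactants: 21 p-coumaric acid
Product: 23 (E)-4-(tert-butyldimethylsilyloxy)cinnamic acid, via tert-butyldimethylsilyl (E)-4-(tert-butyldimethylsilyloxy)cinnamate 22 (not isolated)
Conditions: TBSCl (2.4 equiv), imidazole, DMF, rt; then AcOH/THF/H2O, rt
Reagents that add atoms: tert-butyl(chloro)dimethylsilane, CC(C)(C)[Si](C)(C)Cl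
Why: Double silylation followed by selective hydrolysis of the labile silyl ester leaves the phenol masked as its aryl silyl ether and the acid free, with the E alkene untouched.

Step 18
Reactants: 20 labda-13(16),14-diene-8α,19-diol; 23 (E)-4-(tert-butyldimethylsilyloxy)cinnamic acid
Product: 24 8α-hydroxylabda-13(16),14-dien-19-yl (E)-4-(tert-butyldimethylsilyloxy)cinnamate
Conditions: 23 (1.3 equiv), EDC·HCl, DMAP, CH2Cl2, rt, dark
Reagents that add atoms: none
Why: Steglich esterification acylates the primary C19 hydroxyl, the tertiary 8α-hydroxyl being unreactive under carbodiimide/DMAP conditions at room temperature.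

Step 19
Reactants: 24 8α-hydroxylabda-13(16),14-dien-19-yl (E)-4-(tert-butyldimethylsilyloxy)cinnamate
Product: 25 8α-hydroxylabda-13(16),14-dien-19-yl p-hydroxycinnamate
Conditions: TBAF (1.1 equiv), AcOH (1.1 equiv), THF, 0 °C, dark
Reagents that add atoms: none
Why: Buffered fluoride removes the aryl silyl ether within minutes at 0 °C without cleaving the cinnamate ester or isomerising its E alkene.

**Compound list**
1 | geraniol | CC(C)=CCC/C(C)=C/CO | starting material
2 | geranyl methyl carbonate | CC(C)=CCC/C(C)=C/COC(=O)OC | intermediate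
3 | methyl (3E)-4,8-dimethylnona-3,7-dienoate | CC(C)=CCC/C(C)=C/CC(=O)OC | intermediate
4 | methyl (3E,7E)-9-hydroxy-4,8-dimethylnona-3,7-dienoate | OC/C(C)=C/CC/C(C)=C/CC(=O)OC | intermediate
5 | methyl (3E,7E)-4,8-dimethyl-9-oxonona-3,7-dienoate | O=C/C(C)=C/CC/C(C)=C/CC(=O)OC | intermediate
6 | methyl (3E,7E)-4,8-dimethyldeca-3,7,9-trienoate | C=C/C(C)=C/CC/C(C)=C/CC(=O)OC | intermediate
7 | methacrolein | C=C(C)C=O | starting material
8 | methyl (3E)-6-[(1R,6S)-6-formyl-2,6-dimethylcyclohex-2-en-1-yl]-4-methylhex-3-enoate | O=C[C@@]1(C)CCC=C(C)[C@H]1CC/C(C)=C/CC(=O)OC | intermediate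
9 | methyl (3E)-6-[(1R,6S)-6-(hydroxymethyl)-2,6-dimethylcyclohex-2-en-1-yl]-4-methylhex-3-enoate | OC[C@@]1(C)CCC=C(C)[C@H]1CC/C(C)=C/CC(=O)OC | intermediate
10 | methyl (3E)-6-[(1R,6S)-6-[(tert-butyldiphenylsilyloxy)methyl]-2,6-dimethylcyclohex-2-en-1-yl]-4-methylhex-3-enoate | CC(C)(C)[Si](OC[C@@]1(C)CCC=C(C)[C@H]1CC/C(C)=C/CC(=O)OC)(c1ccccc1)c1ccccc1 | intermediate
11 | (3E)-6-[(1R,6S)-6-[(tert-butyldiphenylsilyloxy)methyl]-2,6-dimethylcyclohex-2-en-1-yl]-4-methylhex-3-enoic acid | CC(C)(C)[Si](OC[C@@]1(C)CCC=C(C)[C@H]1CC/C(C)=C/CC(=O)O)(c1ccccc1)c1ccccc1 | intermediate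
12 | 19-(tert-butyldiphenylsilyloxy)-13,14,15,16-tetranorlabdan-12,8α-olide (4S,5R,8R,9R,10S) | O=C1C[C@@H]2[C@@]3(C)CCC[C@](C)(CO[Si](c4ccccc4)(c4ccccc4)C(C)(C)C)[C@@H]3CC[C@@]2(C)O1 | intermediate
13 | 19-(tert-butyldiphenylsilyloxy)-13,14,15,16-tetranorlabdane-8α,12-diol | OCC[C@@H]1[C@@]2(C)CCC[C@](C)(CO[Si](c3ccccc3)(c3ccccc3)C(C)(C)C)[C@@H]2CC[C@@]1(C)O | intermediate
14 | 19-(tert-butyldiphenylsilyloxy)-8α,12-bis(triethylsilyloxy)-13,14,15,16-tetranorlabdane | CC[Si](CC)(CC)OCC[C@@H]1[C@@]2(C)CCC[C@](C)(CO[Si](c3ccccc3)(c3ccccc3)C(C)(C)C)[C@@H]2CC[C@@]1(C)O[Si](CC)(CC)CC | intermediate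
15 | 19-(tert-butyldiphenylsilyloxy)-8α-(triethylsilyloxy)-13,14,15,16-tetranorlabdan-12-ol | OCC[C@@H]1[C@@]2(C)CCC[C@](C)(CO[Si](c3ccccc3)(c3ccccc3)C(C)(C)C)[C@@H]2CC[C@@]1(C)O[Si](CC)(CC)CC | intermediate
16 | 19-(tert-butyldiphenylsilyloxy)-12-iodo-8α-(triethylsilyloxy)-13,14,15,16-tetranorlabdane | ICC[C@@H]1[C@@]2(C)CCC[C@](C)(CO[Si](c3ccccc3)(c3ccccc3)C(C)(C)C)[C@@H]2CC[C@@]1(C)O[Si](CC)(CC)CC | intermediate
17 | chloroprene | C=CC(Cl)=C | starting material
18 | buta-1,3-dien-2-ylmagnesium chloride | C=CC(=C)[Mg]Cl | intermediate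
19 | 19-(tert-butyldiphenylsilyloxy)-8α-(triethylsilyloxy)labda-13(16),14-diene | C=CC(=C)CC[C@@H]1[C@@]2(C)CCC[C@](C)(CO[Si](c3ccccc3)(c3ccccc3)C(C)(C)C)[C@@H]2CC[C@@]1(C)O[Si](CC)(CC)CC | intermediate
20 | labda-13(16),14-diene-8α,19-diol | C=CC(=C)CC[C@@H]1[C@@]2(C)CCC[C@](C)(CO)[C@@H]2CC[C@@]1(C)O | intermediate
21 | p-coumaric acid | O=C(O)/C=C/c1ccc(O)cc1 | starting material
22 | tert-butyldimethylsilyl (E)-4-(tert-butyldimethylsilyloxy)cinnamate | CC(C)(C)[Si](C)(C)OC(=O)/C=C/c1ccc(O[Si](C)(C)C(C)(C)C)cc1 | intermediate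
23 | (E)-4-(tert-butyldimethylsilyloxy)cinnamic acid | O=C(O)/C=C/c1ccc(O[Si](C)(C)C(C)(C)C)cc1 | intermediate
24 | 8α-hydroxylabda-13(16),14-dien-19-yl (E)-4-(tert-butyldimethylsilyloxy)cinnamate | C=CC(=C)CC[C@@H]1[C@@]2(C)CCC[C@](C)(COC(=O)/C=C/c3ccc(O[Si](C)(C)C(C)(C)C)cc3)[C@@H]2CC[C@@]1(C)O | intermediate
25 | 8α-hydroxylabda-13(16),14-dien-19-yl p-hydroxycinnamate | C=CC(=C)CC[C@@H]1[C@@]2(C)CCC[C@](C)(COC(=O)/C=C/c3ccc(O)cc3)[C@@H]2CC[C@@]1(C)O | target

**Step count**
Total: 19 steps. Longest linear sequence: 17 steps from geraniol (steps 1–13, 15, 16, 18, 19); steps 14 and 17 are side branches.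

**Steps most likely to fail**

Step 5 (key Diels–Alder). The cationic boron catalyst may give insufficient discrimination of the enal faces, or may oligomerise the electron-rich triene before cycloaddition. The regiochemistry and the formyl-endo orientation are properties of the diene/enal pair under Lewis acid and should persist with an achiral promoter, so the fallback gives up catalyst control of absolute configuration and resolves instead. Setting out from 6 and 7, Me2AlCl in CH2Cl2 at −78 °C should give the racemic endo adduct, rac-methyl (3E)-6-[(1R*,6S*)-6-formyl-2,6-dimethylcyclohex-2-en-1-yl]-4-methylhex-3-enoate F1. NaBH4 in MeOH then gives the racemic alcohol, rac-methyl (3E)-6-[(1R*,6S*)-6-(hydroxymethyl)-2,6-dimethylcyclohex-2-en-1-yl]-4-methylhex-3-enoate F2. Acylation with (1S)-camphanic chloride (pyridine, DMAP) gives two diastereomeric esters, the (1S)-camphanate of the (1R,6S)-alcohol F3 and the (1S)-camphanate of the (1S,6R)-alcohol F4, to be separated by chromatography or crystallisation. Methanolysis of F3 (K2CO3, MeOH, 0 °C) releases the alcohol and keeps the side-chain methyl ester, so the route is rejoined at 9.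

Step 9 (ring B closure). The C10 cation may lose H5 to give the C5(10) alkene, which erodes the relay from C5; it may also be attacked on its β face (cis-decalin), and protonation of the β,γ-alkene with direct γ-lactonisation may compete. The fallback replaces substrate-controlled protonation of the acid by reagent-controlled, concerted protonation–cyclisation of the alcohol. Setting out from 10, LiAlH4 (THF, 0 °C) gives the homoallylic alcohol, (3E)-6-[(1R,6S)-6-[(tert-butyldiphenylsilyloxy)methyl]-2,6-dimethylcyclohex-2-en-1-yl]-4-methylhex-3-en-1-ol F5. Cyclisation with the matched enantiomer of a BINOL monoether·SnCl4 Lewis-acid-assisted Brønsted acid (CH2Cl2, −78 °C; the type of reagent that closes homofarnesol to Ambrox) should give the cyclic ether, 19-(tert-butyldiphenylsilyloxy)-8α,12-epoxy-13,14,15,16-tetranorlabdane F6. Oxidation of the ether CH2 (C12) with catalytic RuCl3/NaIO4, as in the conversion of Ambrox into sclareolide, rejoins the route at 12.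

Step 15 (copper-catalysed coupling). Halogen–metal exchange or elimination at the iodide, homocoupling, or bond formation through the allenyl terminus of the dienyl Grignard reagent may divert the coupling. The fallback builds the diene from an alkyne instead. Setting out from 16, lithium acetylide–ethylenediamine in DMSO/THF displaces the iodide to give the terminal alkyne, 19-(tert-butyldiphenylsilyloxy)-8α-(triethylsilyloxy)-15,16-dinorlabd-13-yne F7. Ethylene–alkyne cross enyne metathesis (Grubbs second-generation catalyst, ethylene 1 atm, CH2Cl2, 40 °C) converts the alkyne carbons into C13 and C14 and adds the two methylene termini, rejoining the route at 19.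

**Further compounds**
F1 | step 5 | rac-methyl (3E)-6-[(1R*,6S*)-6-formyl-2,6-dimethylcyclohex-2-en-1-yl]-4-methylhex-3-enoate (both enantiomers) | O=C[C@@]1(C)CCC=C(C)[C@H]1CC/C(C)=C/CC(=O)OC.O=C[C@]1(C)CCC=C(C)[C@@H]1CC/C(C)=C/CC(=O)OC
F2 | step 5 | rac-methyl (3E)-6-[(1R*,6S*)-6-(hydroxymethyl)-2,6-dimethylcyclohex-2-en-1-yl]-4-methylhex-3-enoate (both enantiomers) | OC[C@@]1(C)CCC=C(C)[C@H]1CC/C(C)=C/CC(=O)OC.OC[C@]1(C)CCC=C(C)[C@@H]1CC/C(C)=C/CC(=O)OC
F3 | step 5 | [(1S,2R)-2-[(3E)-6-methoxy-3-methyl-6-oxohex-3-enyl]-1,3-dimethylcyclohex-3-en-1-yl]methyl (1S,4R)-camphanate (ester of 9) | O=C(OC[C@@]1(C)CCC=C(C)[C@H]1CC/C(C)=C/CC(=O)OC)[C@@]12CC[C@@](C)(C(=O)O1)C2(C)C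
F4 | step 5 | (1S,4R)-camphanate of the enantiomeric (1S,6R)-alcohol (diastereomer of F3, discarded) | O=C(OC[C@]1(C)CCC=C(C)[C@@H]1CC/C(C)=C/CC(=O)OC)[C@@]12CC[C@@](C)(C(=O)O1)C2(C)C
F5 | step 9 | (3E)-6-[(1R,6S)-6-[(tert-butyldiphenylsilyloxy)methyl]-2,6-dimethylcyclohex-2-en-1-yl]-4-methylhex-3-en-1-ol | CC(C)(C)[Si](OC[C@@]1(C)CCC=C(C)[C@H]1CC/C(C)=C/CCO)(c1ccccc1)c1ccccc1
F6 | step 9 | 19-(tert-butyldiphenylsilyloxy)-8α,12-epoxy-13,14,15,16-tetranorlabdane | C1C[C@@H]2[C@@]3(C)CCC[C@](C)(CO[Si](c4ccccc4)(c4ccccc4)C(C)(C)C)[C@@H]3CC[C@@]2(C)O1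
F7 | step 15 | 19-(tert-butyldiphenylsilyloxy)-8α-(triethylsilyloxy)-15,16-dinorlabd-13-yne | C#CCC[C@@H]1[C@@]2(C)CCC[C@](C)(CO[Si](c3ccccc3)(c3ccccc3)C(C)(C)C)[C@@H]2CC[C@@]1(C)O[Si](CC)(CC)CC
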